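Take the ratio cZ/cE of the charges, 95.0% for the new flask, and call it the ceiling: the L, in percent of the E charged, that one Z per E allows when Z is the limiting reagent. Use it to decide the next run: does this flask need more J, or more than 25 min?

common to all: E 0.50 mM
- teal: Z 0.475 mM; J 6.5 µM; run made earlier
- green: Z 0.475 mM; J 26 µM; run made earlier
- amber: Z 0.24 mM; J 13 µM; run made earlier
- flask: Z 0.475 mM; J 13 µM; time 25 min

| run | time / min | L / % |
|---|---|---|
| teal | 2.00 | 79.3 |
| teal | 3.00 | 83.9 |
| teal | 6.00 | 90.0 |
| teal | 10.0 | 92.3 |
| teal | 15.0 | 94.4 |
| teal | 25.0 | 94.4 |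
| green | 4.00 | 94.2 |
| green | 8.00 | 95.0 |
| green | 12.0 | 95.1 |
| green | 15.0 | 95.4 |
| green | 20.0 | 95.0 |
| green | 25.0 | 95.3 |
| amber | 5.00 | 48.1 |
| amber | 10.0 | 47.9 |
| amber | 15.0 | 48.3 |
| amber | 20.0 | 47.8 |
| amber | 25.0 | 48.8 |

(readings scatter by 0.3 percentage points)

- a reading or a percentage of L counts all its forms, free or not
- the reaction counts as stopped when no species that holds the E changes by six tenths of a point or more over the second half of the time

1. why nothing more happens at 25 min, or that something still does (it is still moving / forward and back rates have come level / no working catalyst is left / Z has run out first / all of E has reacted)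
2. L at 25 min, in percent of the E charged
3. amount of L if the flask were left three thousand times as long, in percent of the E charged

Test the ceiling on the runs. Amber has a ratio of 48.0% and reads 48.3% at 15.0 min. Green has a ratio of 95.0% and reads 95.1% at 12.0 min. Teal, with a quarter of green's J, still reads 94.4% at 15.0 min. Amber's J lies between teal's and green's, so its lower plateau goes with its lower Z, not with J. J moves the pace: teal reads 90.0% at 6.00 min, and green reads 94.2% as early as 4.00 min.

Now check the time. Green reads 94.2% at 4.00 min. The new flask's product of cJ and time is 3.12 times that of green at that reading. So add no J and wait no longer. Expect L at the ceiling, 95.0%.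

The forecast agrees, with 95%, 95% for the long wait and the verdict "Z has run out first", since “the plateau follows Z and not a fixed conversion”.

The flask gives "Z has run out first", with L at 95.0% and 95.0% for the long wait.

    J + L ⇌ D (K = 1700 M⁻¹, k = 820 M⁻¹ s⁻¹)
    E + Z + J → L + J, rate k2*[E]*[Z]*[J]/(1 + ([E]/sat2)) (1.30 mM, k = 2.00 × 10⁷ M⁻² s⁻¹)

Ask whether this flask has come to rest. At 25.0 min it holds L at 95.0%, level with the ceiling of 95.0%, with E at 5.0% and Z at 0.024% of its charge. The slowest mode has a half-life of 3.23 min, shorter than 25 min. At 250 min Z stands at 0% of its charge and L at 95.0%, so the tenfold wait takes up the last of the Z and leaves L the same at this rounding.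

Now charge E at 1.2 mM and keep the rest. The ceiling reads 39.6%. That neighbour flask gives L at 39.6%, with 60% of its E left.

All runs come from a simulation on assumed constants; the scatter is artificial.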